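**Retrosynthetic overview**

1. The methoxy-para-quinone is made last from 3-methyl-2-alkylphenol 27 by two C–O bond formations in one flask: aerobic ortho-oxygenation, methanol addition para to the original oxygen, and ortho→para quinone transposition.
2. 27 comes from 2-bromo-3-methylphenol 25 and terminal alkene 24 by B-alkyl Suzuki coupling; the bromide fixes the alkyl position between OH and CH3.
3. 24 comes from secondary boronic ester 18 by Zweifel vinylation and an alkyl–alkyl Suzuki coupling with 6-bromohex-1-ene 22 (C1–C8 of the side chain).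
4. 18 comes from (S)-1-bromo-2-methylbutane 6 (chiral pool, C15) by five reagent-controlled boronic ester homologations: three with the diamine-free (R)-lithium carbenoid released in the flask from stannane 5 (C13, C11, C9, all syn; 5 is made from acid 1 in two steps) and two with LiCH2Cl.
5. No ring is built; the only ring is the purchased benzene ring of 25, oxidised to the quinone in the final step.

Assumption: the stereocentre created and destroyed within step 9 (C2 of 20) is left undefined; CIP descriptors of the boron intermediates change with substituent priorities although no centre is ever inverted.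

**Step 1**
Reactants: 1 2,4,6-triisopropylbenzoic acid; 2 iodoethane
Product: 3 ethyl 2,4,6-triisopropylbenzoate
Conditions: K2CO3, DMF, rt
Reagents that add atoms: none
Why: Carboxylate O-alkylation (SN2 at iodoethane) is not affected by the steric shielding of the carbonyl group, and no stereocentre is involved.

**Step 2**
Reactants: 3 ethyl 2,4,6-triisopropylbenzoate
Product: 5 (1R)-1-(trimethylstannyl)ethyl 2,4,6-triisopropylbenzoate, via sparteine-bound lithiated benzoate 4 (not isolated)
Conditions: s-BuLi, (+)-sparteine, Et2O, −78 °C; Me3SnCl; recrystallisation (MeOH) to ≥99:1 er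
Reagents that add atoms: trimethyltin chloride, C[Sn](C)(C)Cl
Why: Sparteine-mediated asymmetric α-deprotonation (Hoppe–Beak type) with s-BuLi/(+)-sparteine removes the pro-R hydrogen to give the configurationally stable (R)-configured sparteine chelate 4, which is stannylated with retention; this C–Sn centre is the source of C9, C11 and C13 of the target.

**Step 3**
Reactants: 6 (2S)-1-bromo-2-methylbutane
Product: 8 4,4,5,5-tetramethyl-2-[(2R)-2-methylbutyl]-1,3,2-dioxaborolane, via Grignard reagent 7 (not isolated)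
Conditions: Mg, THF, rt→40 °C; i-PrOBpin, −78 °C→rt; 1 M HCl
Reagents that add atoms: 2-isopropoxy-4,4,5,5-tetramethyl-1,3,2-dioxaborolane, CC(C)OB1OC(C)(C)C(C)(C)O1
Why: Grignard formation and electrophilic borylation do not touch the β-stereocentre, so the chiral-pool centre becomes C15 of the target unchanged (the descriptor reads R in 8 only because CH2B ranks below ethyl).

**Step 4**
Reactants: 8 4,4,5,5-tetramethyl-2-[(2R)-2-methylbutyl]-1,3,2-dioxaborolane; 5 (1R)-1-(trimethylstannyl)ethyl 2,4,6-triisopropylbenzoate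
Product: 10 4,4,5,5-tetramethyl-2-[(2S,4S)-4-methylhexan-2-yl]-1,3,2-dioxaborolane, via boronate complex 9 (not isolated)
Conditions: 5 (1.3 equiv), n-BuLi, Et2O, −78 °C, 1 h; add 8, −78 °C, 2 h; then 35 °C, 2 h; aq NH4Cl
Reagents that add atoms: none
Why: Lithiation–borylation (stereospecific 1,2-metallate rearrangement): Sn–Li exchange on 5 gives the diamine-free (R)-lithium carbenoid reagent with retention, it adds to boron with retention, and the alkyl group then migrates from boron to carbon anti to the benzoate with inversion, so the reagent sets the new C–B centre (future C13) syn to C15.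

**Step 5**
Reactants: 10 4,4,5,5-tetramethyl-2-[(2S,4S)-4-methylhexan-2-yl]-1,3,2-dioxaborolane
Product: 12 2-[(2R,4S)-2,4-dimethylhexyl]-4,4,5,5-tetramethyl-1,3,2-dioxaborolane, via boronate complex 11 (not isolated)
Conditions: BrCH2Cl (2.5 equiv), n-BuLi (2.0 equiv), Et2O, −78 °C→rt
Reagents that add atoms: bromochloromethane, ClCBr
Why: Matteson homologation with LiCH2Cl made in situ: the boronate forms at −78 °C and the secondary alkyl group migrates with retention on warming after the excess carbenoid has decomposed, so one CH2 (C12) is inserted and no stereocentre is touched.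

**Step 6**
Reactants: 12 2-[(2R,4S)-2,4-dimethylhexyl]-4,4,5,5-tetramethyl-1,3,2-dioxaborolane; 5 (1R)-1-(trimethylstannyl)ethyl 2,4,6-triisopropylbenzoate
Product: 14 2-[(2S,4R,6S)-4,6-dimethyloctan-2-yl]-4,4,5,5-tetramethyl-1,3,2-dioxaborolane, via boronate complex 13 (not isolated)
Conditions: 5 (1.3 equiv), n-BuLi, Et2O, −78 °C, 1 h; add 12, −78 °C, 2 h; then 35 °C, 2 h; aq NH4Cl
Reagents that add atoms: none
Why: Second lithiation–borylation with the same diamine-free (R)-carbenoid reagent made in the flask from 5 (retention at boron, inversion on 1,2-migration) sets the future C11 syn to C13 independently of the existing centres, because the boronic ester is primary and the reagent controls the outcome.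

**Step 7**
Reactants: 14 2-[(2S,4R,6S)-4,6-dimethyloctan-2-yl]-4,4,5,5-tetramethyl-1,3,2-dioxaborolane
Product: 16 4,4,5,5-tetramethyl-2-[(2R,4R,6S)-2,4,6-trimethyloctyl]-1,3,2-dioxaborolane, via boronate complex 15 (not isolated)
Conditions: BrCH2Cl (2.5 equiv), n-BuLi (2.0 equiv), Et2O, −78 °C→rt
Reagents that add atoms: bromochloromethane, ClCBr
Why: Second Matteson CH2 homologation inserts C10 with retention at the migrating carbon, as in step 5.

**Step 8**
Reactants: 16 4,4,5,5-tetramethyl-2-[(2R,4R,6S)-2,4,6-trimethyloctyl]-1,3,2-dioxaborolane; 5 (1R)-1-(trimethylstannyl)ethyl 2,4,6-triisopropylbenzoate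
Product: 18 4,4,5,5-tetramethyl-2-[(2S,4R,6S,8S)-4,6,8-trimethyldecan-2-yl]-1,3,2-dioxaborolane, via boronate complex 17 (not isolated)
Conditions: 5 (1.3 equiv), n-BuLi, Et2O, −78 °C, 1 h; add 16, −78 °C, 2 h; then 35 °C, 2 h; aq NH4Cl
Reagents that add atoms: none
Why: Third lithiation–borylation with the diamine-free (R)-carbenoid reagent made in the flask from 5 sets the future C9 and completes the all-syn tetrad by the same retention/inversion sequence.

**Step 9**
Reactants: 18 4,4,5,5-tetramethyl-2-[(2S,4R,6S,8S)-4,6,8-trimethyldecan-2-yl]-1,3,2-dioxaborolane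
Product: 21 (3S,5S,7S,9S)-3,5,7,9-tetramethylundec-1-ene, via vinyl boronate complex 19 (not isolated), via iodo boronic ester 20 (not isolated)
Conditions: CH2=CHMgBr (4 equiv), THF, rt; I2, MeOH, −78 °C; NaOMe, −78 °C→rt
Reagents that add atoms: vinylmagnesium bromide, C=C[Mg]Br
Why: Zweifel olefination: iodonium-triggered 1,2-migration of the secondary alkyl group with retention, then anti β-elimination of boron and iodide, gives the terminal alkene (C7, C8) without touching C9.

**Step 10**
Reactants: 21 (3S,5S,7S,9S)-3,5,7,9-tetramethylundec-1-ene; 22 6-bromohex-1-ene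
Product: 24 (9R,11R,13S,15S)-9,11,13,15-tetramethylheptadec-1-ene, via alkylborane 23 (not isolated)
Conditions: 9-BBN (1.0 equiv), THF, rt; then 22, Pd(OAc)2 (4 mol%), PCy3 (8 mol%), K3PO4·H2O, THF, rt
Reagents that add atoms: none
Why: Anti-Markovnikov hydroboration gives a primary B-alkyl-9-BBN that couples with the primary alkyl bromide in a Pd/PCy3 alkyl–alkyl Suzuki–Miyaura reaction at room temperature, where β-hydride elimination is suppressed; no stereocentre is involved.

**Step 11**
Reactants: 24 (9R,11R,13S,15S)-9,11,13,15-tetramethylheptadec-1-ene; 25 2-bromo-3-methylphenol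
Product: 27 3-methyl-2-[(9R,11R,13S,15S)-9,11,13,15-tetramethylheptadecyl]phenol, via alkylborane 26 (not isolated)
Conditions: 9-BBN, THF, rt; then 25, Pd(OAc)2/SPhos (5/10 mol%), K3PO4 (3 equiv, aq), THF, 65 °C
Reagents that add atoms: none
Why: B-alkyl Suzuki–Miyaura coupling with a biarylphosphine ligand chosen for the di-ortho-substituted bromide and the free phenoxide forms the aryl–C1' bond exactly between OH and CH3, the position being fixed by the bromide.

**Step 12**
Reactants: 27 3-methyl-2-[(9R,11R,13S,15S)-9,11,13,15-tetramethylheptadecyl]phenol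
Product: 31 5-methoxy-2-methyl-3-[(9R,11R,13S,15S)-9,11,13,15-tetramethylheptadecyl]cyclohexa-2,5-diene-1,4-dione, via ortho-quinone 28 (not isolated), via methoxycatechol 29 (not isolated), via methoxy-ortho-quinone 30 (not isolated)
Conditions: [Cu(MeCN)4]PF6 (10 mol%), N,N'-di-tert-butylethylenediamine (15 mol%), O2 (1 atm), CH2Cl2/MeOH 4:1, 4 Å MS, rt; then HCl (1.25 M in MeOH), 40 °C; aqueous work-up
Reagents that add atoms: dioxygen, O=O; methanol, CO
Why: Proposed new method: a tyrosinase-like diamine–Cu2O2 species should oxygenate the only free ortho carbon of the copper-bound phenolate to give ortho-quinone 28, methanol should add 1,4 at the one unsubstituted enone β-carbon (para to the original C–O; the other β-carbon carries CH3) and Cu/O2 should re-oxidise catechol 29 to vinylogous ester 30, after which acid in methanol should move the methoxy group by ketalisation–elimination to the more stable para-quinone 31, the only para-quinone that the 1,2,4-oxygen pattern allows, so both new C–O bonds are placed by the substrate; the closest known reaction types are the Cu/diamine aerobic ortho-oxygenation of phenols to ortho-quinones, the formation of 4-methoxy-ortho-quinones when catechols are oxidised in methanol, and the acid-catalysed isomerisation of 4-alkoxy-1,2-quinones to 2-alkoxy-1,4-quinones, which have not been combined into a one-flask phenol to 2-methoxy-1,4-benzoquinone conversion.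

**Compound list**

1 | 2,4,6-triisopropylbenzoic acid | OC(=O)c1c(C(C)C)cc(C(C)C)cc1C(C)C | starting material
2 | iodoethane | CCI | starting material
3 | ethyl 2,4,6-triisopropylbenzoate | CCOC(=O)c1c(C(C)C)cc(C(C)C)cc1C(C)C | intermediate
4 | (1R)-1-lithioethyl 2,4,6-triisopropylbenzoate as its (+)-sparteine chelate (diamine not drawn; not isolated) | [Li][C@H](C)OC(=O)c1c(C(C)C)cc(C(C)C)cc1C(C)C | intermediate
5 | (1R)-1-(trimethylstannyl)ethyl 2,4,6-triisopropylbenzoate | C[Sn](C)(C)[C@H](C)OC(=O)c1c(C(C)C)cc(C(C)C)cc1C(C)C | intermediate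
6 | (2S)-1-bromo-2-methylbutane | CC[C@H](C)CBr | starting material
7 | [(2S)-2-methylbutyl]magnesium bromide (not isolated) | CC[C@H](C)C[Mg]Br | intermediate
8 | 4,4,5,5-tetramethyl-2-[(2R)-2-methylbutyl]-1,3,2-dioxaborolane | CC[C@H](C)CB1OC(C)(C)C(C)(C)O1 | intermediate
9 | lithium boronate complex of 8 and the lithium carbenoid made from 5: boron carries the (2R)-2-methylbutyl group and the (1R)-1-(2,4,6-triisopropylbenzoyloxy)ethyl group (not isolated) | [Li+].CC[C@H](C)C[B-]1(OC(C)(C)C(C)(C)O1)[C@H](C)OC(=O)c2c(C(C)C)cc(C(C)C)cc2C(C)C | intermediate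
10 | 4,4,5,5-tetramethyl-2-[(2S,4S)-4-methylhexan-2-yl]-1,3,2-dioxaborolane | CC[C@H](C)C[C@H](C)B1OC(C)(C)C(C)(C)O1 | intermediate
11 | lithium boronate complex of 10 and LiCH2Cl: boron carries the (2S,4S)-4-methylhexan-2-yl group and CH2Cl (not isolated) | [Li+].CC[C@H](C)C[C@H](C)[B-]1(CCl)OC(C)(C)C(C)(C)O1 | intermediate
12 | 2-[(2R,4S)-2,4-dimethylhexyl]-4,4,5,5-tetramethyl-1,3,2-dioxaborolane | CC[C@H](C)C[C@H](C)CB1OC(C)(C)C(C)(C)O1 | intermediate
13 | lithium boronate complex of 12 and the lithium carbenoid made from 5: boron carries the (2R,4S)-2,4-dimethylhexyl group and the (1R)-1-(2,4,6-triisopropylbenzoyloxy)ethyl group (not isolated) | [Li+].CC[C@H](C)C[C@H](C)C[B-]1(OC(C)(C)C(C)(C)O1)[C@H](C)OC(=O)c2c(C(C)C)cc(C(C)C)cc2C(C)C | intermediate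
14 | 2-[(2S,4R,6S)-4,6-dimethyloctan-2-yl]-4,4,5,5-tetramethyl-1,3,2-dioxaborolane | CC[C@H](C)C[C@H](C)C[C@H](C)B1OC(C)(C)C(C)(C)O1 | intermediate
15 | lithium boronate complex of 14 and LiCH2Cl: boron carries the (2S,4R,6S)-4,6-dimethyloctan-2-yl group and CH2Cl (not isolated) | [Li+].CC[C@H](C)C[C@H](C)C[C@H](C)[B-]1(CCl)OC(C)(C)C(C)(C)O1 | intermediate
16 | 4,4,5,5-tetramethyl-2-[(2R,4R,6S)-2,4,6-trimethyloctyl]-1,3,2-dioxaborolane | CC[C@H](C)C[C@H](C)C[C@H](C)CB1OC(C)(C)C(C)(C)O1 | intermediate
17 | lithium boronate complex of 16 and the lithium carbenoid made from 5: boron carries the (2R,4R,6S)-2,4,6-trimethyloctyl group and the (1R)-1-(2,4,6-triisopropylbenzoyloxy)ethyl group (not isolated) | [Li+].CC[C@H](C)C[C@H](C)C[C@H](C)C[B-]1(OC(C)(C)C(C)(C)O1)[C@H](C)OC(=O)c2c(C(C)C)cc(C(C)C)cc2C(C)C | intermediate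
18 | 4,4,5,5-tetramethyl-2-[(2S,4R,6S,8S)-4,6,8-trimethyldecan-2-yl]-1,3,2-dioxaborolane | CC[C@H](C)C[C@H](C)C[C@H](C)C[C@H](C)B1OC(C)(C)C(C)(C)O1 | intermediate
19 | bromomagnesium vinyl boronate complex of 18: boron carries the (2S,4R,6S,8S)-4,6,8-trimethyldecan-2-yl group and vinyl (not isolated) | Br[Mg+].CC[C@H](C)C[C@H](C)C[C@H](C)C[C@H](C)[B-]1(C=C)OC(C)(C)C(C)(C)O1 | intermediate
20 | 2-[(2RS,3S,5S,7S,9S)-1-iodo-3,5,7,9-tetramethylundecan-2-yl]-4,4,5,5-tetramethyl-1,3,2-dioxaborolane (both C2 epimers; not isolated) | CC[C@H](C)C[C@H](C)C[C@H](C)C[C@H](C)C(CI)B1OC(C)(C)C(C)(C)O1 | intermediate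
21 | (3S,5S,7S,9S)-3,5,7,9-tetramethylundec-1-ene | CC[C@H](C)C[C@H](C)C[C@H](C)C[C@H](C)C=C | intermediate
22 | 6-bromohex-1-ene | BrCCCCC=C | starting material
23 | 9-[(3R,5R,7S,9S)-3,5,7,9-tetramethylundecyl]-9-borabicyclo[3.3.1]nonane (not isolated) | CC[C@H](C)C[C@H](C)C[C@H](C)C[C@H](C)CCB1C2CCCC1CCC2 | intermediate
24 | (9R,11R,13S,15S)-9,11,13,15-tetramethylheptadec-1-ene | CC[C@H](C)C[C@H](C)C[C@H](C)C[C@H](C)CCCCCCC=C | intermediate
25 | 2-bromo-3-methylphenol | Cc1cccc(O)c1Br | starting material
26 | 9-[(9R,11R,13S,15S)-9,11,13,15-tetramethylheptadecyl]-9-borabicyclo[3.3.1]nonane (not isolated) | CC[C@H](C)C[C@H](C)C[C@H](C)C[C@H](C)CCCCCCCCB1C2CCCC1CCC2 | intermediate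
27 | 3-methyl-2-[(9R,11R,13S,15S)-9,11,13,15-tetramethylheptadecyl]phenol | CC[C@H](C)C[C@H](C)C[C@H](C)C[C@H](C)CCCCCCCCc1c(C)cccc1O | intermediate
28 | 4-methyl-3-[(9R,11R,13S,15S)-9,11,13,15-tetramethylheptadecyl]cyclohexa-3,5-diene-1,2-dione (not isolated) | CC[C@H](C)C[C@H](C)C[C@H](C)C[C@H](C)CCCCCCCCC1=C(C)C=CC(=O)C1=O | intermediate
29 | 5-methoxy-4-methyl-3-[(9R,11R,13S,15S)-9,11,13,15-tetramethylheptadecyl]benzene-1,2-diol (not isolated) | CC[C@H](C)C[C@H](C)C[C@H](C)C[C@H](C)CCCCCCCCc1c(C)c(OC)cc(O)c1O | intermediate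
30 | 5-methoxy-4-methyl-3-[(9R,11R,13S,15S)-9,11,13,15-tetramethylheptadecyl]cyclohexa-3,5-diene-1,2-dione (not isolated) | CC[C@H](C)C[C@H](C)C[C@H](C)C[C@H](C)CCCCCCCCC1=C(C)C(OC)=CC(=O)C1=O | intermediate
31 | 5-methoxy-2-methyl-3-[(9R,11R,13S,15S)-9,11,13,15-tetramethylheptadecyl]cyclohexa-2,5-diene-1,4-dione (CNP0330767.1) | CC[C@H](C)C[C@H](C)C[C@H](C)C[C@H](C)CCCCCCCCC1=C(C)C(=O)C=C(OC)C1=O | target

**Step count and risks**

Total step count: 12. Longest linear sequence: 11 steps (1, 2, 4–12, from acid 1 through stannane 5 to 31); counted from bromide 6 the main chain is 10 steps (3–12).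

The three steps most likely to fail:

Step 12 (the proposed new step). Risks are radical C–C/C–O coupling of the para-unsubstituted phenol instead of ortho-oxygenation, tautomerisation of the alkyl-substituted ortho-quinone to a quinone methide, copper-mediated ring cleavage in methanol, and incomplete ortho→para transposition. The fallback uses known reactions only, sets out from phenol 27 and comes back at target 31. Ortho-selective bromination at the one free ortho position (NBS, cat. i-Pr2NH, CH2Cl2, 0 °C) gives 6-bromo-3-methyl-2-[(9R,11R,13S,15S)-9,11,13,15-tetramethylheptadecyl]phenol F1. Copper-mediated methanolysis of the aryl bromide (NaOMe, CuI, DMF/MeOH, 110 °C) gives the guaiacol 6-methoxy-3-methyl-2-[(9R,11R,13S,15S)-9,11,13,15-tetramethylheptadecyl]phenol F2. Teuber oxidation of the free para position with Fremy's salt (KH2PO4 buffer, acetone/water, rt) then gives 31.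

Step 11. The bromide is flanked by OH and CH3 and the phenol is unprotected, so oxidative addition and transmetallation may be slow and protodeboronation of 26 may win. The fallback replaces the Suzuki coupling by a Negishi coupling on a protected arene; it sets out from alkylborane 26 (made from 24 as in step 11) and comes back at 27. Iodination of the borane (I2, NaOMe, THF/MeOH) gives (9R,11R,13S,15S)-1-iodo-9,11,13,15-tetramethylheptadecane F3. Zinc insertion (Zn dust, LiCl, THF, 40 °C) gives [(9R,11R,13S,15S)-9,11,13,15-tetramethylheptadecyl]zinc iodide F4. This is coupled (Pd(OAc)2/CPhos, THF, rt) with 2-bromo-1-(methoxymethoxy)-3-methylbenzene F5, made from 25 with MOMCl and i-Pr2NEt, to give 1-(methoxymethoxy)-3-methyl-2-[(9R,11R,13S,15S)-9,11,13,15-tetramethylheptadecyl]benzene F6. HCl in methanol removes the acetal and gives 27.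

Step 10. The 5-hexenyl–palladium intermediate can cyclise or β-eliminate, and any excess 9-BBN would hydroborate the second alkene. The fallback replaces the Pd coupling by a copper-catalysed Grignard–tosylate coupling; it sets out from alkylborane 23 (made from 21 as in step 10) and comes back at 24. Oxidation (NaOH, H2O2) gives (3S,5S,7S,9S)-3,5,7,9-tetramethylundecan-1-ol F7. TsCl/pyridine gives (3S,5S,7S,9S)-3,5,7,9-tetramethylundecyl 4-methylbenzenesulfonate F8. Coupling with hex-5-en-1-ylmagnesium bromide F9 (from 22 and Mg) under Li2CuCl4 catalysis (THF, −20 °C→rt) gives 24.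

**Further compounds**

F1 | step 12 | 6-bromo-3-methyl-2-[(9R,11R,13S,15S)-9,11,13,15-tetramethylheptadecyl]phenol | CC[C@H](C)C[C@H](C)C[C@H](C)C[C@H](C)CCCCCCCCc1c(C)ccc(Br)c1O
F2 | step 12 | 6-methoxy-3-methyl-2-[(9R,11R,13S,15S)-9,11,13,15-tetramethylheptadecyl]phenol | CC[C@H](C)C[C@H](C)C[C@H](C)C[C@H](C)CCCCCCCCc1c(C)ccc(OC)c1O
F3 | step 11 | (9R,11R,13S,15S)-1-iodo-9,11,13,15-tetramethylheptadecane | CC[C@H](C)C[C@H](C)C[C@H](C)C[C@H](C)CCCCCCCCI
F4 | step 11 | [(9R,11R,13S,15S)-9,11,13,15-tetramethylheptadecyl]zinc iodide | CC[C@H](C)C[C@H](C)C[C@H](C)C[C@H](C)CCCCCCCC[Zn]I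
F5 | step 11 | 2-bromo-1-(methoxymethoxy)-3-methylbenzene | COCOc1cccc(C)c1Br
F6 | step 11 | 1-(methoxymethoxy)-3-methyl-2-[(9R,11R,13S,15S)-9,11,13,15-tetramethylheptadecyl]benzene | CC[C@H](C)C[C@H](C)C[C@H](C)C[C@H](C)CCCCCCCCc1c(C)cccc1OCOC
F7 | step 10 | (3S,5S,7S,9S)-3,5,7,9-tetramethylundecan-1-ol | CC[C@H](C)C[C@H](C)C[C@H](C)C[C@H](C)CCO
F8 | step 10 | (3S,5S,7S,9S)-3,5,7,9-tetramethylundecyl 4-methylbenzenesulfonate | CC[C@H](C)C[C@H](C)C[C@H](C)C[C@H](C)CCOS(=O)(=O)c1ccc(C)cc1
F9 | step 10 | hex-5-en-1-ylmagnesium bromide | C=CCCCC[Mg]Br
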